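**Plan**

- Retrosynthesis: the aryl ether O–CH2 bond is cut last (Mitsunobu), the oxirane goes back to an E-allylic alcohol, the tertiary hydroxyl of the lactone goes back to a 3-methylfuran-2(5H)-one, and the lactone ring is then cut at O1–C5 and at C2–C3 (lactone numbering O1, C2 carbonyl, C3, C4, C5), so that the carboxyl unit leaves as CO plus water.
- Enabling feature: C5–C4–C3(CH3) of the γ-lactone ring is a but-2-ynyl carbinol in disguise. C5 is a propargylic carbinol carbon, C4 and C3 are the alkyne carbons, and the C3 methyl is the alkyne methyl. SN2′ palladation at C3, CO insertion and closure of the carboxyl oxygen on C5 build the ring in one operation.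
- Forward order: but-2-ynal plus a propargyl unit gives a diynol; carboalumination and hydroxymethylation of its terminal alkyne build the E-trisubstituted allylic alcohol; silylation and mesylation follow; then the carbonylative lactonisation (furanone ring), desilylation, epoxidation (oxirane ring), radical hydration at C3 and etherification with the coumarin.
- Stereochemistry: lactone C5 comes from the propargylic carbinol (centre to allene axis to centre, net inversion); C3 from 1,3-induction by C5 in the oxygenation; the oxirane from D-(−)-tartrate control; the E-alkene from syn-carbometalation.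
- The coumarin is attached last because its conjugated C3=C4 bond would not be expected to survive the radical hydration.

Key step: step 5

Remark: but-2-ynal and 7-hydroxy-8-methoxycoumarin are taken as purchasable (the aldehyde can also be set free from its commercial diethyl acetal).

**Route**

Step 1
Reactants: 1 but-2-ynal; 2 3-bromoprop-1-yne (propargyl bromide)
Product: 6 (S)-hepta-1,5-diyn-4-ol, via allenylmagnesium bromide 3 (not isolated), via B-allenyldiisopinocampheylborane 4 (not isolated), via homopropargyl diisopinocampheylborinate 5 (not isolated)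
Conditions: 2, Mg, HgCl2 (cat.), Et2O, 0 °C; (−)-Ipc2BOMe, Et2O, −78 °C to rt; 1, −100 °C; then NaOH, H2O2, 0 °C to rt
Reagents that add atoms: none
Why: Asymmetric allenylboration of the Brown type, in which the allenylborane delivers its propargyl terminus through a six-membered chair transition state (SE2′) and the isopinocampheyl groups of the (+)-α-pinene series should direct it to the Si face of the aldehyde, setting C4 as S.

Step 2
Reactants: 6 (S)-hepta-1,5-diyn-4-ol
Product: 8 (2E,5S)-3-methyloct-2-en-6-yne-1,5-diol, via alkenyl(dimethyl)alane 7 (not isolated)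
Conditions: Me3Al, Cp2ZrCl2 (cat.), CH2Cl2, 0 °C to rt; then n-BuLi, THF, −30 °C; (CH2O)n, rt; aq. HCl, 0 °C
Reagents that add atoms: trimethylaluminium, C[Al](C)C; formaldehyde (from paraformaldehyde), C=O
Why: Zirconium-catalysed carboalumination (Negishi) adds methyl and aluminium syn across the terminal alkyne only, with aluminium at the terminus, and hydroxymethylation of the derived alanate goes with retention, so the trisubstituted alkene should be fixed as E while the much slower internal alkyne and the carbinol centre stay untouched.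

Step 3
Reactants: 8 (2E,5S)-3-methyloct-2-en-6-yne-1,5-diol
Product: 9 (4S,6E)-8-[(tert-butyldimethylsilyl)oxy]-6-methyloct-6-en-2-yn-4-ol
Conditions: TBSCl (1.05 equiv), imidazole, CH2Cl2, −20 °C
Reagents that add atoms: tert-butyldimethylsilyl chloride, CC(C)(C)[Si](C)(C)Cl
Why: Silylation should be selective for the unhindered primary allylic hydroxyl over the secondary propargylic one.

Step 4
Reactants: 9 (4S,6E)-8-[(tert-butyldimethylsilyl)oxy]-6-methyloct-6-en-2-yn-4-ol
Product: 10 (4S,6E)-8-[(tert-butyldimethylsilyl)oxy]-6-methyloct-6-en-2-yn-4-yl methanesulfonate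
Conditions: MsCl, Et3N, CH2Cl2, −40 to 0 °C; used crude
Reagents that add atoms: methanesulfonyl chloride, CS(=O)(=O)Cl
Why: Sulfonylation at oxygen leaves C4 untouched (retention) and installs the leaving group needed for SN2′ ionisation.

Step 5
Reactants: 10 (4S,6E)-8-[(tert-butyldimethylsilyl)oxy]-6-methyloct-6-en-2-yn-4-yl methanesulfonate
Product: 12 (R)-5-[(E)-4-[(tert-butyldimethylsilyl)oxy]-2-methylbut-2-en-1-yl]-3-methylfuran-2(5H)-one, via (aR)-allenic acid 11 (not isolated)
Conditions: Pd(PPh3)4 (5 mol %), CO (1 atm), 2,6-lutidine, THF/H2O, rt; then AgNO3 (20 mol %), acetone, rt, dark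
Reagents that add atoms: carbon monoxide, [C-]#[O+]; water, O
Why: Zerovalent palladium ionises the propargylic mesylate by SN2′ attack at the methyl-bearing alkyne carbon anti to the leaving group, the allenylpalladium species inserts CO and the acyl–Pd bond is hydrolysed, so the carbinol stereocentre is stored as the axis of (aR)-allenic acid 11 with its carboxyl carbon on the future C3; monovalent silver then activates the remote allene π bond and the carboxyl oxygen adds to the former carbinol carbon, with protodemetalation at the central carbon. The closest known reaction type is the palladium-catalysed hydroxycarbonylation of enantioenriched propargylic sulfonates to 2,3-dienoic acids followed by silver nitrate cyclisation to 2(5H)-furanones. The single ring (the furanone) closes in a 5-endo-trig mode, the oxygen attacking the sp2 terminus of the allene whose C4=C5 π bond lies inside the forming ring. The only new stereocentre, C5, is controlled by the allene axis: the carboxyl group sits on the face opposite to the departed mesylate and can reach C5 only from that side, which should give net inversion, (4S)-mesylate to (5R)-furanone. The step needs SN2′ over direct substitution and anti over syn ionisation, which the unhindered methyl-capped alkyne terminus, the sulfonate leaving group and the phosphine-ligated palladium should secure, and it needs closure onto the allene and not onto the isolated trisubstituted alkene, which the conjugated geometry secures by placing only the allene terminus within reach of the carboxyl oxygen. 2,6-Lutidine takes up the methanesulfonic acid so that the silyl ether should survive.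

Step 6
Reactants: 12 (R)-5-[(E)-4-[(tert-butyldimethylsilyl)oxy]-2-methylbut-2-en-1-yl]-3-methylfuran-2(5H)-one
Product: 13 (R)-5-[(E)-4-hydroxy-2-methylbut-2-en-1-yl]-3-methylfuran-2(5H)-one
Conditions: HF·pyridine, pyridine, THF, 0 °C
Reagents that add atoms: none
Why: Fluoride-mediated desilylation under buffered acidic conditions frees the allylic alcohol without a base strong enough to epimerise the γ-position of the furanone.

Step 7
Reactants: 13 (R)-5-[(E)-4-hydroxy-2-methylbut-2-en-1-yl]-3-methylfuran-2(5H)-one
Product: 14 (R)-5-{[(2R,3R)-3-(hydroxymethyl)-2-methyloxiran-2-yl]methyl}-3-methylfuran-2(5H)-one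
Conditions: Ti(OiPr)4 (10 mol %), D-(−)-diethyl tartrate (12 mol %), t-BuOOH, 4 Å MS, CH2Cl2, −20 °C
Reagents that add atoms: tert-butyl hydroperoxide, CC(C)(C)OO
Why: Sharpless asymmetric epoxidation, in which the titanium tartrate complex binds the allylic hydroxyl and delivers oxygen to one alkene face under reagent control (D-(−)-tartrate should give the 2R,3R epoxide from an E-3-methylalk-2-en-1-ol), while the electron-poor furanone alkene is inert to the electrophilic oxidant.

Step 8
Reactants: 14 (R)-5-{[(2R,3R)-3-(hydroxymethyl)-2-methyloxiran-2-yl]methyl}-3-methylfuran-2(5H)-one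
Product: 16 (3R,5S)-3-hydroxy-5-{[(2R,3R)-3-(hydroxymethyl)-2-methyloxiran-2-yl]methyl}-3-methyloxolan-2-one, via tertiary hydroperoxide 15 (not isolated)
Conditions: Mn(dpm)3 (tris(dipivaloylmethanato)manganese, 5 mol %), PhSiH3, O2 (1 atm), i-PrOH/CH2Cl2, 0 °C; then P(OEt)3
Reagents that add atoms: dioxygen, O=O
Why: Mukaiyama-type hydration of an α,β-unsaturated lactone, in which a manganese hydride transfers a hydrogen atom to C4, the tertiary α-acyl radical at C3 is trapped by O2 on the face anti to the C5 substituent (1,3-induction) and the phosphite reduces the hydroperoxide with retention, so the hydroxyl should end up trans to the side chain (3R); no other alkene is present at this stage.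

Step 9
Reactants: 16 (3R,5S)-3-hydroxy-5-{[(2R,3R)-3-(hydroxymethyl)-2-methyloxiran-2-yl]methyl}-3-methyloxolan-2-one; 17 7-hydroxy-8-methoxy-2H-chromen-2-one
Product: 18 7-{[(2R,3R)-3-{[(2S,4R)-4-hydroxy-4-methyl-5-oxooxolan-2-yl]methyl}-3-methyloxiran-2-yl]methoxy}-8-methoxy-2H-chromen-2-one (target)
Conditions: PPh3, DIAD, THF, 0 °C to rt
Reagents that add atoms: none
Why: Mitsunobu etherification, in which the acidic 7-hydroxyl of the coumarin displaces the activated primary hydroxyl at a CH2 carbon, so no stereocentre is touched and the tertiary alcohol and the oxirane should not react.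

**Compound list**

1 | but-2-ynal | CC#CC=O | starting material
2 | 3-bromoprop-1-yne (propargyl bromide) | C#CCBr | starting material
3 | allenylmagnesium bromide | C=C=C[Mg]Br | intermediate
4 | B-allenyldiisopinocampheylborane, (+)-α-pinene series | C=C=CB([C@@H]1C[C@@H]2C[C@H]([C@H]1C)C2(C)C)[C@@H]1C[C@@H]2C[C@H]([C@H]1C)C2(C)C | intermediate
5 | (S)-hepta-1,5-diyn-4-yl diisopinocampheylborinate | C#CC[C@H](OB([C@@H]1C[C@@H]2C[C@H]([C@H]1C)C2(C)C)[C@@H]1C[C@@H]2C[C@H]([C@H]1C)C2(C)C)C#CC | intermediate
6 | (S)-hepta-1,5-diyn-4-ol | C#CC[C@H](O)C#CC | intermediate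
7 | dimethyl[(1E,4S)-4-(dimethylalumanyloxy)-2-methylhept-1-en-5-yn-1-yl]alumane | C[Al](C)/C=C(\C)C[C@H](O[Al](C)C)C#CC | intermediate
8 | (2E,5S)-3-methyloct-2-en-6-yne-1,5-diol | OC/C=C(\C)C[C@H](O)C#CC | intermediate
9 | (4S,6E)-8-[(tert-butyldimethylsilyl)oxy]-6-methyloct-6-en-2-yn-4-ol | CC(C)(C)[Si](C)(C)OC/C=C(\C)C[C@H](O)C#CC | intermediate
10 | (4S,6E)-8-[(tert-butyldimethylsilyl)oxy]-6-methyloct-6-en-2-yn-4-yl methanesulfonate | CC(C)(C)[Si](C)(C)OC/C=C(\C)C[C@H](OS(C)(=O)=O)C#CC | intermediate
11 | (aR,6E)-8-[(tert-butyldimethylsilyl)oxy]-2,6-dimethylocta-2,3,6-trienoic acid | OC(=O)C(C)=[C@]=C([H])C/C(C)=C/CO[Si](C)(C)C(C)(C)C | intermediate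
12 | (R)-5-[(E)-4-[(tert-butyldimethylsilyl)oxy]-2-methylbut-2-en-1-yl]-3-methylfuran-2(5H)-one | CC(C)(C)[Si](C)(C)OC/C=C(\C)C[C@@H]1C=C(C)C(=O)O1 | intermediate
13 | (R)-5-[(E)-4-hydroxy-2-methylbut-2-en-1-yl]-3-methylfuran-2(5H)-one | OC/C=C(\C)C[C@@H]1C=C(C)C(=O)O1 | intermediate
14 | (R)-5-{[(2R,3R)-3-(hydroxymethyl)-2-methyloxiran-2-yl]methyl}-3-methylfuran-2(5H)-one | OC[C@H]1O[C@]1(C)C[C@@H]1C=C(C)C(=O)O1 | intermediate
15 | (3R,5R)-3-hydroperoxy-5-{[(2R,3R)-3-(hydroxymethyl)-2-methyloxiran-2-yl]methyl}-3-methyloxolan-2-one | OC[C@H]1O[C@]1(C)C[C@@H]1C[C@@](C)(OO)C(=O)O1 | intermediate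
16 | (3R,5S)-3-hydroxy-5-{[(2R,3R)-3-(hydroxymethyl)-2-methyloxiran-2-yl]methyl}-3-methyloxolan-2-one | OC[C@H]1O[C@]1(C)C[C@@H]1C[C@@](C)(O)C(=O)O1 | intermediate
17 | 7-hydroxy-8-methoxy-2H-chromen-2-one | COc1c(O)ccc2ccc(=O)oc12 | starting material
18 | 7-{[(2R,3R)-3-{[(2S,4R)-4-hydroxy-4-methyl-5-oxooxolan-2-yl]methyl}-3-methyloxiran-2-yl]methoxy}-8-methoxy-2H-chromen-2-one | COc1c(OC[C@H]2O[C@]2(C)C[C@@H]2C[C@@](C)(O)C(=O)O2)ccc2ccc(=O)oc12 | target

**Count and risks**

Total step count: 9. Longest linear sequence: 9 steps (from but-2-ynal).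

Steps most likely to fail:

Step 5. The allenyl- and propargylpalladium species may interconvert, or the allenylpalladium may be racemised by a second palladium before CO insertion, so that the axis and then C5 lose enantiopurity; direct hydrolysis of the mesylate is a second drain. The fallback sets out from 9 and comes back at 12, and it closes the ring at the acyl–oxygen bond with the C5–O bond already in place. A Mitsunobu inversion of 9 with 4-nitrobenzoic acid (PPh3, DIAD) would give (4R,6E)-8-[(tert-butyldimethylsilyl)oxy]-6-methyloct-6-en-2-yn-4-yl 4-nitrobenzoate F1, and methanolysis (K2CO3, MeOH) the (4R)-alcohol F2. Hydroxyl-directed trans-hydroalumination with NaAlH2(OCH2CH2OMe)2 followed by iodinolysis would give the (2Z)-2-iodo-dienol F3. Carbonylative lactonisation of this vinyl iodide (PdCl2(PPh3)2, CO, K2CO3, THF) should then form the furanone with retention at the carbinol, which is 12.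

Step 8. Capture of the planar C3 radical by O2 may show poor facial selectivity, since only 1,3-induction from C5 steers it, and hydrogen transfer to the radical (plain reduction) may outrun oxygenation. The fallback sets out from 12 and comes back at 16, and it uses an enolate and a bulky electrophilic oxidant in place of the radical. Conjugate reduction of 12 with [(Ph3P)CuH]6 would give the saturated (5S)-3-methyl lactone F4 (both C3 epimers usable). Enolisation with KN(SiMe3)2 at −78 °C and oxidation with 2-(phenylsulfonyl)-3-phenyloxaziridine (Davis reagent) should hydroxylate anti to the C5 substituent and give the (3R,5R)-hydroxy lactone silyl ether F5. Bu4NF would give the (3R,5R)-diol F6, and the tartrate-controlled epoxidation of step 7 applied to F6 would give 16.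

Step 2. Chemoselectivity may be lost: the aluminium alkoxide next to the internal alkyne could direct a second carbometalation or an isomerisation, and the alanate may be hydroxymethylated only in part. The fallback sets out from 6 and comes back at 8, and it builds the E-alkene by hydroalumination, iodination and cuprate coupling. Silylation of 6 (TBSCl, imidazole) would give (S)-tert-butyl(hepta-1,5-diyn-4-yloxy)dimethylsilane F7. Deprotonation of the terminal alkyne (n-BuLi, −78 °C) and addition to paraformaldehyde would give (S)-5-[(tert-butyldimethylsilyl)oxy]octa-2,6-diyn-1-ol F8. Hydroxyl-directed trans-hydroalumination of that alkyne alone (NaAlH2(OCH2CH2OMe)2) and iodinolysis would give the (2Z)-3-iodoalkenol F9. Me2CuLi should replace iodine by methyl with retention to give the E-allylic alcohol F10, and Bu4NF would then give 8.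

Further compounds
F1 | step 5 | (4R,6E)-8-[(tert-butyldimethylsilyl)oxy]-6-methyloct-6-en-2-yn-4-yl 4-nitrobenzoate | CC(C)(C)[Si](C)(C)OC/C=C(\C)C[C@@H](OC(=O)c1ccc(cc1)[N+](=O)[O-])C#CC
F2 | step 5 | (4R,6E)-8-[(tert-butyldimethylsilyl)oxy]-6-methyloct-6-en-2-yn-4-ol | CC(C)(C)[Si](C)(C)OC/C=C(\C)C[C@@H](O)C#CC
F3 | step 5 | (2Z,4R,6E)-8-[(tert-butyldimethylsilyl)oxy]-2-iodo-6-methylocta-2,6-dien-4-ol | CC(C)(C)[Si](C)(C)OC/C=C(\C)C[C@@H](O)/C=C(/C)I
F4 | step 8 | (5S)-5-[(E)-4-[(tert-butyldimethylsilyl)oxy]-2-methylbut-2-en-1-yl]-3-methyloxolan-2-one (C3 epimers) | CC(C)(C)[Si](C)(C)OC/C=C(\C)C[C@@H]1CC(C)C(=O)O1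
F5 | step 8 | (3R,5R)-5-[(E)-4-[(tert-butyldimethylsilyl)oxy]-2-methylbut-2-en-1-yl]-3-hydroxy-3-methyloxolan-2-one | CC(C)(C)[Si](C)(C)OC/C=C(\C)C[C@@H]1C[C@@](C)(O)C(=O)O1
F6 | step 8 | (3R,5R)-3-hydroxy-5-[(E)-4-hydroxy-2-methylbut-2-en-1-yl]-3-methyloxolan-2-one | OC/C=C(\C)C[C@@H]1C[C@@](C)(O)C(=O)O1
F7 | step 2 | (S)-tert-butyl(hepta-1,5-diyn-4-yloxy)dimethylsilane | C#CC[C@H](O[Si](C)(C)C(C)(C)C)C#CC
F8 | step 2 | (S)-5-[(tert-butyldimethylsilyl)oxy]octa-2,6-diyn-1-ol | OCC#CC[C@H](O[Si](C)(C)C(C)(C)C)C#CC
F9 | step 2 | (2Z,5S)-5-[(tert-butyldimethylsilyl)oxy]-3-iodooct-2-en-6-yn-1-ol | OC/C=C(\I)C[C@H](O[Si](C)(C)C(C)(C)C)C#CC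
F10 | step 2 | (2E,5S)-5-[(tert-butyldimethylsilyl)oxy]-3-methyloct-2-en-6-yn-1-ol | OC/C=C(\C)C[C@H](O[Si](C)(C)C(C)(C)C)C#CC
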